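48.8% of product stood in the amber flask at 15.0 min, the same within a scatter of 0.3 percentage points as at 2.50 min, so I asked first what had stopped it.

the same everywhere: solid substrate 0.050 M

| flask | partner | temperature | remark | time |
|---|---|---|---|---|
| amber | 0.050 M | 100 °C | the very flask that is asked about, followed so far |  |
| blue | 0.075 M | 106 °C | run made earlier |  |
| flask | 0.0500 M | 100 °C |  | 20 min |

| run | time / min | product / % | solid substrate / % |
|---|---|---|---|
| amber | 2.50 | 48.8 | 19.5 |
| amber | 5.00 | 48.8 | 19.1 |
| amber | 6.00 | 47.9 | 19.2 |
| amber | 10.0 | 48.1 | 19.5 |
| amber | 12.0 | 49.0 | 19.4 |
| amber | 15.0 | 48.8 | 18.8 |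
| blue | 0.200 | 34.6 | 59.3 |
| blue | 0.667 | 50.6 | 20.2 |
| blue | 1.00 | 50.7 | 18.1 |
| blue | 1.50 | 50.3 | 17.8 |
| blue | 2.50 | 50.3 | 17.9 |
| blue | 3.00 | 49.7 | 18.1 |
| blue | 4.00 | 50.2 | 18.3 |

(standard deviation of a reading: 0.3 percentage points)

- Saturday's: at 20 min raise the temperature by 15 K, then wait 10 min
- Monday's: change nothing and wait 10 min more
- Thursday's: at 20 min add partner, 50.0% of the amount charged, then wait 10 min
- Tuesday's: at 20 min take out 90% of the product then present, then wait 10 min

- given per volume of solution although it is solid: solid substrate
- product taken out counts as made
- candidate steps: solid substrate <-> dissolved substrate; dissolved substrate + partner -> product; partner -> decomposed reagent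
- at the start none of the solid substrate is in solution
- additions bring no volume worth counting

- product, in percent of the solid substrate first charged, at 20 min
- the remedy with the largest gain of product, or "none" below 2 percentage points (Saturday's / Monday's / Thursday's / Tuesday's / none)
- product present, with what was taken out counted in, in percent of the solid substrate first charged, after Saturday's
- product present, with what was taken out counted in, in percent of the solid substrate first charged, after Monday's

Amber still held 18.8% as solid substrate, and the balance put 32.4% in solution as dissolved substrate. Substrate was therefore at hand, and I took the partner to be the limiting reagent.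

So I asked what became of a partner molecule. It meets a fork: it joins dissolved substrate and gives product, or it decomposes. By the amber reading at 15.0 min, 48.8% of the partner charged had ended in product. I called this the capture share, product made per partner charged, a selectivity. The blue flask, hotter at 106 °C and with 0.075 M of partner, read 33.5% at 4.00 min, less than amber.

That raised the last question: what can a remedy add? I reckoned the product gained as the amber capture share times the c(partner) added. Saturday's, Monday's and Tuesday's add no partner, so I reckoned no gain from them. Thursday's adds 0.0250 M, which at the amber share I put at 24 points, more than the margin.

The forecast gave 48.6% now, 48.6% after Saturday's and 48.6% after Monday's, and it chose Thursday's: “Only fresh partner helps”. Where I had 24 points, it said perhaps 20 points.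

The flask gave 48.6%, 48.6% and 48.6%, with 0% of the partner left at 20.0 min. Thursday's was best and brought 37 points, more than my reckoning.

    solid substrate ⇌ dissolved substrate, rate k1*(cs1 - [dissolved substrate]) while solid is left; crystals form when [dissolved substrate] > cs1 (solubility = 16.0 mM, k = 0.120 /s)
    dissolved substrate + partner → product (k = 20.0 /M/s, Ea = 59.0 kJ/mol)
    partner → decomposed reagent (k = 0.0600 /s, Ea = 95.0 kJ/mol)
    (constants at 100 °C)

The neighbour flask held 0.020 M of solid substrate, its other charges as in amber, which made 2.50 equiv of partner. At the amber capture share its partner could make 122% of that charge, more than the charge holds, so I expected substrate to end first there. The neighbour flask gave 98.8% at 20.0 min, and the first charge to run out was the solid substrate, of which 1.2% stayed, solid or dissolved, against 51.4% in the asked flask.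

The earlier runs and the new flask stem from a simulated flask on assumed constants; the scatter is artificial.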